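**Retrosynthetic overview**

1. The (Z)-4-hydroxycinnamate is attached last, at the C15 hydroxyl of (13S)-labd-7-ene-2α,15-diol (Z-iodoacrylate ester, then aryl coupling), so the labile Z alkene meets no hydride, strong acid or strong base.
2. Ring A (C1–C4) is the second ring. C2–C3 is formed by a carbonyl-ene closure of a C4 isopropenyl group onto a C2 aldehyde; enone formation and methyl cuprate addition give the C4 gem-dimethyl group, and a dissolving-metal reduction gives the equatorial 2α-hydroxyl.
3. Ring B is the first ring and carries the strategy. The cyclohexene C5–C6–C7=C8–C9–C10, with the contiguous stereocentres C5, C10 (quaternary) and C9 beside the C7=C8 alkene, is a Diels–Alder retron. Cutting C9–C10 and C5–C6 gives a (Z)-2-silyloxy diene (C6–C9 with the whole C11–C15 chain) and ethyl (E)-2-methyl-4-oxopent-2-enoate (C5=C10 with C20, the C1 ester and the C4 acetyl).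
4. The diene comes from (S)-citronellol, which supplies C13; the dienophile comes from methylglyoxal by a Wittig reaction.

Key step: step 8

**Remarks**

- Labdane numbering is used for atoms. In the monocyclic intermediates the ring is numbered C1 = labdane C10, C2 = C9, C3 = C8, C4 = C7, C5 = C6, C6 = C5.
- Assumption: the ketone-bound dienophile is taken to react through its s-trans complex, held by the α-C–H···O contact. On that model the (R)-configured catalyst exposes the face that leads to the (5R,9R,10R) adduct. If the facial sense proves opposite, the (S)-catalyst is used with no other change.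

**Route**

Step 1
Reactants: 1 (S)-citronellol [(3S)-3,7-dimethyloct-6-en-1-ol]
Product: 2 benzyl (3S)-3,7-dimethyloct-6-en-1-yl ether
Conditions: NaH, BnBr, Bu4NI (cat.), THF, 0 °C → rt
Reagents that add atoms: benzyl bromide, BrCc1ccccc1
Why: Williamson etherification of the primary alkoxide gives a benzyl ether that should survive every step up to step 19, where it is removed together with the ketone reduction; C13 is not touched.

Step 2
Reactants: 2 benzyl (3S)-3,7-dimethyloct-6-en-1-yl ether
Product: 4 (4S)-6-(benzyloxy)-4-methylhexan-1-ol, via aldehyde 3 (not isolated)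
Conditions: O3, CH2Cl2/MeOH, −78 °C; then NaBH4, −78 °C → rt
Reagents that add atoms: ozone, [O-][O+]=O
Why: Ozonolysis of the electron-rich trisubstituted alkene with reductive work-up is much faster than oxidation of the benzyl ether at −78 °C and turns the alkene carbon into C9 as a primary alcohol.

Step 3
Reactants: 4 (4S)-6-(benzyloxy)-4-methylhexan-1-ol
Product: 5 benzyl (3S)-6-bromo-3-methylhexyl ether
Conditions: CBr4, PPh3, CH2Cl2, 0 °C
Reagents that add atoms: tetrabromomethane, BrC(Br)(Br)Br
Why: Appel bromination converts the primary alcohol into the bromide under neutral conditions.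

Step 4
Reactants: 5 benzyl (3S)-6-bromo-3-methylhexyl ether; 6 acrolein (prop-2-enal)
Product: 8 (7S)-9-(benzyloxy)-7-methylnon-1-en-3-ol, via Grignard reagent 7 (not isolated)
Conditions: Mg, THF, rt; then 6, −78 °C
Reagents that add atoms: none
Why: Grignard formation and 1,2-addition to acrolein join C9 to C8 and bring in C7 and C6; the new carbinol centre is oxidised in step 5, so its configuration does not matter.

Step 5
Reactants: 8 (7S)-9-(benzyloxy)-7-methylnon-1-en-3-ol
Product: 9 (7S)-9-(benzyloxy)-7-methylnon-1-en-3-one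
Conditions: Dess–Martin periodinane, NaHCO3, CH2Cl2, 0 °C
Reagents that add atoms: none
Why: Dess–Martin oxidation of the allylic alcohol gives the vinyl ketone under buffered, non-nucleophilic conditions; the ketone is used at once.

Step 6
Reactants: 9 (7S)-9-(benzyloxy)-7-methylnon-1-en-3-one
Product: 10 {[(3Z,7S)-9-(benzyloxy)-7-methylnona-1,3-dien-3-yl]oxy}tri(propan-2-yl)silane
Conditions: iPr3SiOTf, Et3N, CH2Cl2, −78 → 0 °C
Reagents that add atoms: triisopropylsilyl trifluoromethanesulfonate, CC(C)[Si](OS(=O)(=O)C(F)(F)F)(C(C)C)C(C)C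
Why: Soft enolisation (silyl triflate and amine) at the only α-CH2 of the vinyl ketone gives the 2-silyloxy diene, with the Z enol ether (chain cis to oxygen, "outside" on the diene) favoured as for simple alkyl vinyl ketones.

Step 7
Reactants: 11 methylglyoxal (2-oxopropanal); 12 ethyl 2-(triphenylphosphoranylidene)propanoate
Product: 13 ethyl (E)-2-methyl-4-oxopent-2-enoate
Conditions: 40% aq 11, CH2Cl2, rt
Reagents that add atoms: none
Why: Wittig olefination with the stabilised, α-branched ylide takes place at the aldehyde carbonyl, far more electrophilic than the ketone, and gives the E trisubstituted alkene (ester trans to acetyl).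

Step 8
Reactants: 10 {[(3Z,7S)-9-(benzyloxy)-7-methylnona-1,3-dien-3-yl]oxy}tri(propan-2-yl)silane; 13 ethyl (E)-2-methyl-4-oxopent-2-enoate
Product: 14 ethyl (1R,2R,6R)-6-acetyl-2-[(3S)-5-(benzyloxy)-3-methylpentyl]-1-methyl-3-{[tri(propan-2-yl)silyl]oxy}cyclohex-3-ene-1-carboxylate
Conditions: [C24H25BNO]NTf2 (R-configured N-protonated B-o-tolyl oxazaborolidine from (R)-diphenylprolinol and Tf2NH, 20 mol %), 13 (1.5 equiv), CH2Cl2, −78 → −20 °C
Reagents that add atoms: none
Why: This is a Lewis-acid-catalysed, concerted but asynchronous [4+2] cycloaddition, closest to the known oxazaborolidinium-catalysed Diels–Alder additions of 2-silyloxydienes to enones and quinones: boron binds the more basic ketone oxygen of 13, the enol-ether carbon C9 bonds first to C10 (β to the activated ketone) and C6 then closes onto C5. Ring B is closed as a six-membered carbocycle by intermolecular union of the four-carbon diene (C6–C9) with the two-carbon dienophile (C5=C10), which leaves the C7=C8 silyl enol ether in place. C10 and C5 are set by the catalyst, which shields one face of the bound dienophile (the ester has no α-hydrogen, so only the ketone can be held in the two-point α-C–H···O mode), and their trans acetyl/ester relation is copied from the E alkene. C9 is set relative to them by the acetyl-endo transition state and the Z enol ether geometry, which should place C11 cis to the C10 methyl and to the acetyl group. The step needs C9-to-C10 regiochemistry against steric demand, which the matched polarisation of the 2-silyloxy diene and the ketone-complexed dienophile should secure, and it needs endo and facial selectivity, which come from the catalyst and not from the remote C13 centre.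

Step 9
Reactants: 14 ethyl (1R,2R,6R)-6-acetyl-2-[(3S)-5-(benzyloxy)-3-methylpentyl]-1-methyl-3-{[tri(propan-2-yl)silyl]oxy}cyclohex-3-ene-1-carboxylate
Product: 15 ethyl (1S,2R,6S)-2-[(3S)-5-(benzyloxy)-3-methylpentyl]-1-methyl-6-(prop-1-en-2-yl)-3-{[tri(propan-2-yl)silyl]oxy}cyclohex-3-ene-1-carboxylate
Conditions: Ph3PCH3Br, KOtBu, THF, 0 → 40 °C
Reagents that add atoms: methyltriphenylphosphonium bromide, C[P+](c1ccccc1)(c1ccccc1)c1ccccc1.[Br-]
Why: Wittig methylenation turns the acetyl group into the C4 isopropenyl group; the neopentyl ester without α-hydrogen and the silyl enol ether are inert, and the hindered C5–H should not be removed by the ylide, so C5 keeps its configuration (the descriptors change only through priorities).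

Step 10
Reactants: 15 ethyl (1S,2R,6S)-2-[(3S)-5-(benzyloxy)-3-methylpentyl]-1-methyl-6-(prop-1-en-2-yl)-3-{[tri(propan-2-yl)silyl]oxy}cyclohex-3-ene-1-carboxylate
Product: 17 ethyl (1S,2R,6S)-2-[(3S)-5-(benzyloxy)-3-methylpentyl]-1-methyl-6-(prop-1-en-2-yl)-3-{[(trifluoromethyl)sulfonyl]oxy}cyclohex-3-ene-1-carboxylate, via cesium enolate 16 (not isolated)
Conditions: CsF, PhNTf2, DME, rt
Reagents that add atoms: N-phenylbis(trifluoromethanesulfonimide), O=S(=O)(N(c1ccccc1)S(=O)(=O)C(F)(F)F)C(F)(F)F
Why: Fluoride cleaves the silyl enol ether to the regiodefined enolate, which is O-triflated in the flask (direct silyl enol ether to enol triflate exchange); no other enolisable carbonyl is present, so the double bond stays at C7=C8.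

Step 11
Reactants: 17 ethyl (1S,2R,6S)-2-[(3S)-5-(benzyloxy)-3-methylpentyl]-1-methyl-6-(prop-1-en-2-yl)-3-{[(trifluoromethyl)sulfonyl]oxy}cyclohex-3-ene-1-carboxylate
Product: 18 ethyl (1S,2S,6S)-2-[(3S)-5-(benzyloxy)-3-methylpentyl]-1,3-dimethyl-6-(prop-1-en-2-yl)cyclohex-3-ene-1-carboxylate
Conditions: Fe(acac)3 (10 mol %), MeMgBr, THF/NMP, −30 → 0 °C
Reagents that add atoms: methylmagnesium bromide, C[Mg]Br
Why: Iron-catalysed cross-coupling of the alkenyl triflate with the methyl Grignard reagent should be faster than addition to the hindered ester and puts C17 on C8 with the C7=C8 alkene in place.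

Step 12
Reactants: 18 ethyl (1S,2S,6S)-2-[(3S)-5-(benzyloxy)-3-methylpentyl]-1,3-dimethyl-6-(prop-1-en-2-yl)cyclohex-3-ene-1-carboxylate
Product: 19 {(1S,2S,6S)-2-[(3S)-5-(benzyloxy)-3-methylpentyl]-1,3-dimethyl-6-(prop-1-en-2-yl)cyclohex-3-en-1-yl}methanol
Conditions: LiAlH4, THF, 0 °C → rt
Reagents that add atoms: none
Why: Hydride reduction of the neopentyl ester gives the primary alcohol (C1); the alkenes and the benzyl ether are inert.

Step 13
Reactants: 19 {(1S,2S,6S)-2-[(3S)-5-(benzyloxy)-3-methylpentyl]-1,3-dimethyl-6-(prop-1-en-2-yl)cyclohex-3-en-1-yl}methanol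
Product: 20 (1S,2S,6S)-2-[(3S)-5-(benzyloxy)-3-methylpentyl]-1,3-dimethyl-6-(prop-1-en-2-yl)cyclohex-3-ene-1-carbaldehyde
Conditions: Dess–Martin periodinane, NaHCO3, CH2Cl2, rt
Reagents that add atoms: none
Why: Dess–Martin oxidation gives the non-enolisable neopentyl aldehyde without touching the alkenes.

Step 14
Reactants: 20 (1S,2S,6S)-2-[(3S)-5-(benzyloxy)-3-methylpentyl]-1,3-dimethyl-6-(prop-1-en-2-yl)cyclohex-3-ene-1-carbaldehyde
Product: 21 (1S,2S,6S)-2-[(3S)-5-(benzyloxy)-3-methylpentyl]-1-(2-methoxyethenyl)-1,3-dimethyl-6-(prop-1-en-2-yl)cyclohex-3-ene (E/Z mixture)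
Conditions: MeOCH2PPh3Cl, KOtBu, THF, 0 °C → rt
Reagents that add atoms: (methoxymethyl)triphenylphosphonium chloride, COC[P+](c1ccccc1)(c1ccccc1)c1ccccc1.[Cl-]
Why: Wittig one-carbon homologation with the methoxymethylene ylide adds C2 as an enol ether; both alkene isomers are hydrolysed in step 15.

Step 15
Reactants: 21 (1S,2S,6S)-2-[(3S)-5-(benzyloxy)-3-methylpentyl]-1-(2-methoxyethenyl)-1,3-dimethyl-6-(prop-1-en-2-yl)cyclohex-3-ene
Product: 22 2-{(1S,2S,6S)-2-[(3S)-5-(benzyloxy)-3-methylpentyl]-1,3-dimethyl-6-(prop-1-en-2-yl)cyclohex-3-en-1-yl}acetaldehyde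
Conditions: 1 M aq HCl, THF, 0 °C → rt
Reagents that add atoms: water, O
Why: Acid hydrolysis of the enol ether in a water-rich medium gives the C2 aldehyde, since capture of the oxocarbenium ion by water should outrun attack by the isopropenyl group.

Step 16
Reactants: 22 2-{(1S,2S,6S)-2-[(3S)-5-(benzyloxy)-3-methylpentyl]-1,3-dimethyl-6-(prop-1-en-2-yl)cyclohex-3-en-1-yl}acetaldehyde
Product: 23 15-(benzyloxy)-19-norlabda-4(18),7-dien-2β-ol (5α-H, 9α-H, 10β-CH3, 13S; the 2β epimer is expected to predominate)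
Conditions: Me2AlCl (2 equiv), CH2Cl2, −78 → −20 °C
Reagents that add atoms: none
Why: In this Lewis-acid-promoted intramolecular carbonyl-ene reaction of type 2 (tether on the central ene carbon, as in 5-methylhex-5-enal to 3-methylenecyclohexanol) the isopropenyl CH2 (C3) adds to the aldehyde carbon C2 while a methyl hydrogen passes to oxygen, which closes ring A as a trans-decalin because C4 and C1 are already trans on ring B; the chair-like bicyclic transition state should give mainly the axial 2β-alcohol, but C2 is erased in step 17 and set in step 19, so either epimer serves.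

Step 17
Reactants: 23 15-(benzyloxy)-19-norlabda-4(18),7-dien-2β-ol
Product: 25 15-(benzyloxy)-19-norlabda-3,7-dien-2-one, via exocyclic-methylene ketone 24 (not isolated)
Conditions: Dess–Martin periodinane, NaHCO3, CH2Cl2, 0 °C; then 1,8-diazabicyclo[5.4.0]undec-7-ene (0.1 equiv), 0 °C
Reagents that add atoms: none
Why: Dess–Martin oxidation gives the β,γ-unsaturated ketone, which the amidine base isomerises through the dienolate into the conjugated endocyclic enone (the thermodynamic isomer); catalytic base at 0 °C should not remove the γ-hydrogen at C5.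

Step 18
Reactants: 25 15-(benzyloxy)-19-norlabda-3,7-dien-2-one
Product: 27 15-(benzyloxy)labd-7-en-2-one, via trimethylsilyl enol ether 26 (not isolated)
Conditions: MeLi, CuI, Et2O/THF, 0 °C; Me3SiCl, −78 → −20 °C; then 1 M aq HCl
Reagents that add atoms: methyllithium, [Li]C
Why: Silyl-chloride-accelerated conjugate addition of lithium dimethylcuprate to the β-methyl enone (the isophorone to 3,3,5,5-tetramethylcyclohexanone type) creates the C4 gem-dimethyl group, so no new stereocentre arises, and the acidic work-up returns the ketone.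

Step 19
Reactants: 27 15-(benzyloxy)labd-7-en-2-one
Product: 28 (2S,5S,9S,10S,13S)-labd-7-ene-2α,15-diol
Conditions: Li, NH3(l), THF, tBuOH, −78 → −33 °C; then NH4Cl
Reagents that add atoms: none
Why: Dissolving-metal reduction should give the thermodynamically favoured equatorial 2α-alcohol (hydride reagents would be steered by the axial C19 and C20 methyls to the axial 2β epimer), and the same Birch-type conditions cleave the benzyl ether while the isolated C7=C8 alkene is not reduced.

Step 20
Reactants: 28 (2S,5S,9S,10S,13S)-labd-7-ene-2α,15-diol; 29 (Z)-3-iodoprop-2-enoic acid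
Product: 30 (2S,5S,9S,10S,13S)-2α-hydroxylabd-7-en-15-yl (Z)-3-iodoprop-2-enoate
Conditions: 29 (1.05 equiv), N,N'-dicyclohexylcarbodiimide, 4-(dimethylamino)pyridine (cat.), CH2Cl2, −20 → 0 °C, dark
Reagents that add atoms: none
Why: Steglich esterification at low temperature with a limiting amount of acid should select the primary C15 hydroxyl over the secondary C2 hydroxyl, with the Z-iodoalkene geometry kept.

Step 21
Reactants: 30 (2S,5S,9S,10S,13S)-2α-hydroxylabd-7-en-15-yl (Z)-3-iodoprop-2-enoate; 31 (4-hydroxyphenyl)boronic acid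
Product: 32 (2S,5S,9S,10S,13S)-2α-hydroxylabd-7-en-15-yl (Z)-3-(4-hydroxyphenyl)prop-2-enoate (CNP0301213.1)
Conditions: 31 (1.5 equiv), Pd(PPh3)4 (5 mol %), aq K3PO4, THF, rt, dark
Reagents that add atoms: none
Why: Suzuki–Miyaura coupling of a (Z)-β-iodoacrylate proceeds with retention of alkene geometry at room temperature and tolerates the free phenol and the secondary alcohol, so the Z-coumarate is formed last and without protecting groups.

**Compound list**

1 | (S)-citronellol, (3S)-3,7-dimethyloct-6-en-1-ol | CC(C)=CCC[C@H](C)CCO | starting material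
2 | benzyl (3S)-3,7-dimethyloct-6-en-1-yl ether | CC(C)=CCC[C@H](C)CCOCc1ccccc1 | intermediate
3 | (4S)-6-(benzyloxy)-4-methylhexanal (formed in the flask) | O=CCC[C@H](C)CCOCc1ccccc1 | intermediate
4 | (4S)-6-(benzyloxy)-4-methylhexan-1-ol | OCCC[C@H](C)CCOCc1ccccc1 | intermediate
5 | benzyl (3S)-6-bromo-3-methylhexyl ether | BrCCC[C@H](C)CCOCc1ccccc1 | intermediate
6 | acrolein, prop-2-enal | C=CC=O | starting material
7 | [(4S)-6-(benzyloxy)-4-methylhexyl]magnesium bromide (formed in the flask) | Br[Mg]CCC[C@H](C)CCOCc1ccccc1 | intermediate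
8 | (7S)-9-(benzyloxy)-7-methylnon-1-en-3-ol (both C3 epimers) | C=CC(O)CCC[C@H](C)CCOCc1ccccc1 | intermediate
9 | (7S)-9-(benzyloxy)-7-methylnon-1-en-3-one | C=CC(=O)CCC[C@H](C)CCOCc1ccccc1 | intermediate
10 | {[(3Z,7S)-9-(benzyloxy)-7-methylnona-1,3-dien-3-yl]oxy}tri(propan-2-yl)silane | C=C/C(O[Si](C(C)C)(C(C)C)C(C)C)=C/CC[C@H](C)CCOCc1ccccc1 | intermediate
11 | methylglyoxal, 2-oxopropanal | CC(=O)C=O | starting material
12 | ethyl 2-(triphenylphosphoranylidene)propanoate | CCOC(=O)C(C)=P(c1ccccc1)(c1ccccc1)c1ccccc1 | starting material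
13 | ethyl (E)-2-methyl-4-oxopent-2-enoate | CCOC(=O)/C(C)=C/C(C)=O | intermediate
14 | ethyl (1R,2R,6R)-6-acetyl-2-[(3S)-5-(benzyloxy)-3-methylpentyl]-1-methyl-3-{[tri(propan-2-yl)silyl]oxy}cyclohex-3-ene-1-carboxylate | CC(C)[Si](C(C)C)(C(C)C)OC1=CC[C@@H](C(C)=O)[C@](C)(C(=O)OCC)[C@H]1CC[C@H](C)CCOCc1ccccc1 | intermediate
15 | ethyl (1S,2R,6S)-2-[(3S)-5-(benzyloxy)-3-methylpentyl]-1-methyl-6-(prop-1-en-2-yl)-3-{[tri(propan-2-yl)silyl]oxy}cyclohex-3-ene-1-carboxylate | CC(C)[Si](C(C)C)(C(C)C)OC1=CC[C@@H](C(C)=C)[C@](C)(C(=O)OCC)[C@H]1CC[C@H](C)CCOCc1ccccc1 | intermediate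
16 | cesium enolate of the C8 ketone, ring configuration as in 15 (formed in the flask) | [Cs+].[O-]C1=CC[C@@H](C(C)=C)[C@](C)(C(=O)OCC)[C@H]1CC[C@H](C)CCOCc1ccccc1 | intermediate
17 | ethyl (1S,2R,6S)-2-[(3S)-5-(benzyloxy)-3-methylpentyl]-1-methyl-6-(prop-1-en-2-yl)-3-{[(trifluoromethyl)sulfonyl]oxy}cyclohex-3-ene-1-carboxylate | O=S(=O)(OC1=CC[C@@H](C(C)=C)[C@](C)(C(=O)OCC)[C@H]1CC[C@H](C)CCOCc1ccccc1)C(F)(F)F | intermediate
18 | ethyl (1S,2S,6S)-2-[(3S)-5-(benzyloxy)-3-methylpentyl]-1,3-dimethyl-6-(prop-1-en-2-yl)cyclohex-3-ene-1-carboxylate | CC1=CC[C@@H](C(C)=C)[C@](C)(C(=O)OCC)[C@H]1CC[C@H](C)CCOCc1ccccc1 | intermediate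
19 | {(1S,2S,6S)-2-[(3S)-5-(benzyloxy)-3-methylpentyl]-1,3-dimethyl-6-(prop-1-en-2-yl)cyclohex-3-en-1-yl}methanol | CC1=CC[C@@H](C(C)=C)[C@](C)(CO)[C@H]1CC[C@H](C)CCOCc1ccccc1 | intermediate
20 | (1S,2S,6S)-2-[(3S)-5-(benzyloxy)-3-methylpentyl]-1,3-dimethyl-6-(prop-1-en-2-yl)cyclohex-3-ene-1-carbaldehyde | CC1=CC[C@@H](C(C)=C)[C@](C)(C=O)[C@H]1CC[C@H](C)CCOCc1ccccc1 | intermediate
21 | (1S,2S,6S)-2-[(3S)-5-(benzyloxy)-3-methylpentyl]-1-(2-methoxyethenyl)-1,3-dimethyl-6-(prop-1-en-2-yl)cyclohex-3-ene (E/Z mixture) | CC1=CC[C@@H](C(C)=C)[C@](C)(C=COC)[C@H]1CC[C@H](C)CCOCc1ccccc1 | intermediate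
22 | 2-{(1S,2S,6S)-2-[(3S)-5-(benzyloxy)-3-methylpentyl]-1,3-dimethyl-6-(prop-1-en-2-yl)cyclohex-3-en-1-yl}acetaldehyde | CC1=CC[C@@H](C(C)=C)[C@](C)(CC=O)[C@H]1CC[C@H](C)CCOCc1ccccc1 | intermediate
23 | 15-(benzyloxy)-19-norlabda-4(18),7-dien-2β-ol (5α-H, 9α-H, 10β-CH3, 13S) | CC1=CC[C@H]2C(=C)C[C@@H](O)C[C@]2(C)[C@H]1CC[C@H](C)CCOCc1ccccc1 | intermediate
24 | 15-(benzyloxy)-19-norlabda-4(18),7-dien-2-one (formed in the flask) | CC1=CC[C@H]2C(=C)CC(=O)C[C@]2(C)[C@H]1CC[C@H](C)CCOCc1ccccc1 | intermediate
25 | 15-(benzyloxy)-19-norlabda-3,7-dien-2-one | CC1=CC[C@H]2C(C)=CC(=O)C[C@]2(C)[C@H]1CC[C@H](C)CCOCc1ccccc1 | intermediate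
26 | 15-(benzyloxy)-2-(trimethylsilyloxy)labda-2,7-diene (formed in the flask) | CC1=CC[C@H]2C(C)(C)C=C(O[Si](C)(C)C)C[C@]2(C)[C@H]1CC[C@H](C)CCOCc1ccccc1 | intermediate
27 | 15-(benzyloxy)labd-7-en-2-one | CC1=CC[C@H]2C(C)(C)CC(=O)C[C@]2(C)[C@H]1CC[C@H](C)CCOCc1ccccc1 | intermediate
28 | (2S,5S,9S,10S,13S)-labd-7-ene-2α,15-diol | CC1=CC[C@H]2C(C)(C)C[C@H](O)C[C@]2(C)[C@H]1CC[C@H](C)CCO | intermediate
29 | (Z)-3-iodoprop-2-enoic acid | OC(=O)/C=C\I | starting material
30 | (2S,5S,9S,10S,13S)-2α-hydroxylabd-7-en-15-yl (Z)-3-iodoprop-2-enoate | CC1=CC[C@H]2C(C)(C)C[C@H](O)C[C@]2(C)[C@H]1CC[C@H](C)CCOC(=O)/C=C\I | intermediate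
31 | (4-hydroxyphenyl)boronic acid | OB(O)c1ccc(O)cc1 | starting material
32 | (2S,5S,9S,10S,13S)-2α-hydroxylabd-7-en-15-yl (Z)-3-(4-hydroxyphenyl)prop-2-enoate, CNP0301213.1 | CC1=CC[C@H]2C(C)(C)C[C@H](O)C[C@]2(C)[C@H]1CC[C@H](C)CCOC(=O)/C=C\c1ccc(O)cc1 | target

**Step count**

Total: 21 steps. Longest linear sequence: 20 steps (steps 1–6 and 8–21, from 1); step 7 is the one-step branch to the dienophile.

**Three steps most likely to fail**

Step 8. The β,β-disubstituted methyl ketone may bind the catalyst in more than one conformation, which would erode or reverse facial discrimination. Bond formation between the substituted diene terminus C9 and the quaternary C10 may also be slow enough for open-chain Michael addition of the enol ether or silyl transfer to compete. The fallback sets out from 10 and 12 and returns at 14. It replaces the ketone of the dienophile by an aldehyde, whose formyl C–H···O binding is the best-established mode and which is less hindered and more electrophilic, with the same polarisation (C10 is β to the formyl group). Wittig reaction of 12 with 2,2-dimethoxyacetaldehyde should give ethyl (E)-4,4-dimethoxy-2-methylbut-2-enoate F1. Aqueous formic acid unmasks ethyl (E)-2-methyl-4-oxobut-2-enoate F2. Cycloaddition with 10 under the (S)-configured [C24H25BNO]NTf2 (the formyl-bound complex presents the opposite face to the ketone-bound one) should give the C5-formyl adduct F3. MeMgBr in THF at −78 °C adds to the aldehyde only and gives the 1-hydroxyethyl compound F4 as carbinol epimers, and Dess–Martin oxidation returns 14.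

Step 16. The aluminium-bound aldehyde must pass a transition state in which the oxygen and the hydrogen-donating methyl lie syn to the axial C10 methyl. If hydrogen transfer lags behind C–C bond formation, the tertiary C4 cation can capture chloride, lose a proton toward C5 or give alkene mixtures. The fallback sets out from 22 and returns at 25, without passing through 23 and 24. Oxidation with NaClO2/NaH2PO4/2-methylbut-2-ene gives the acetic acid F5, and oxalyl chloride with catalytic DMF gives the acid chloride F6. SnCl4 in CH2Cl2 at −78 °C brings about cationic acylation of the isopropenyl group (six-membered closure, chloride capture at C4) to the β-chloro ketone F7. 1,8-Diazabicyclo[5.4.0]undec-7-ene then eliminates hydrogen chloride into conjugation and gives 25.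

Step 18. Conjugate addition at C4 may be slow because the incoming methyl becomes syn-axial to the C10 methyl, so that 1,2-addition or simple enolisation of the enone takes over. The fallback sets out from 23 and returns at 27. It is a Mukaiyama-type hydrogen-atom-transfer hydromethylation of the exocyclic methylene, which needs no approach of a bulky organometallic to C4. Fe(acac)3, PhSiH3 and formaldehyde N-mesylhydrazone (from methanesulfonohydrazide and aqueous formaldehyde) in THF/MeOH should give the N′-alkyl sulfonohydrazide F8 by addition of the tertiary C4 radical to the hydrazone carbon; the 1,1-disubstituted alkene should take up the hydrogen atom much faster than the hindered trisubstituted C7=C8 alkene. Warming with Et3N in MeOH expels methanesulfinate and dinitrogen and leaves the gem-dimethyl alcohol F9, and Dess–Martin oxidation gives 27.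

**Further compounds**

F1 | step 8 | ethyl (E)-4,4-dimethoxy-2-methylbut-2-enoate | CCOC(=O)/C(C)=C/C(OC)OC
F2 | step 8 | ethyl (E)-2-methyl-4-oxobut-2-enoate | CCOC(=O)/C(C)=C/C=O
F3 | step 8 | ethyl (1R,2R,6R)-2-[(3S)-5-(benzyloxy)-3-methylpentyl]-6-formyl-1-methyl-3-{[tri(propan-2-yl)silyl]oxy}cyclohex-3-ene-1-carboxylate | CC(C)[Si](C(C)C)(C(C)C)OC1=CC[C@@H](C=O)[C@](C)(C(=O)OCC)[C@H]1CC[C@H](C)CCOCc1ccccc1
F4 | step 8 | 1-hydroxyethyl analogue of 14 (C5 carries CH(OH)CH3, carbinol epimers, ring configuration as in 14) | CC(C)[Si](C(C)C)(C(C)C)OC1=CC[C@@H](C(C)O)[C@](C)(C(=O)OCC)[C@H]1CC[C@H](C)CCOCc1ccccc1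
F5 | step 16 | 2-{(1S,2S,6S)-2-[(3S)-5-(benzyloxy)-3-methylpentyl]-1,3-dimethyl-6-(prop-1-en-2-yl)cyclohex-3-en-1-yl}acetic acid | CC1=CC[C@@H](C(C)=C)[C@](C)(CC(=O)O)[C@H]1CC[C@H](C)CCOCc1ccccc1
F6 | step 16 | 2-{(1S,2S,6S)-2-[(3S)-5-(benzyloxy)-3-methylpentyl]-1,3-dimethyl-6-(prop-1-en-2-yl)cyclohex-3-en-1-yl}acetyl chloride | CC1=CC[C@@H](C(C)=C)[C@](C)(CC(=O)Cl)[C@H]1CC[C@H](C)CCOCc1ccccc1
F7 | step 16 | 15-(benzyloxy)-4-chloro-19-norlabd-7-en-2-one (C4 epimers) | CC1=CC[C@H]2C(C)(Cl)CC(=O)C[C@]2(C)[C@H]1CC[C@H](C)CCOCc1ccccc1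
F8 | step 18 | N′-{[15-(benzyloxy)-2β-hydroxy-19-norlabd-7-en-4-yl]methyl}methanesulfonohydrazide (C4 epimers) | CC1=CC[C@H]2C(C)(CNNS(C)(=O)=O)C[C@@H](O)C[C@]2(C)[C@H]1CC[C@H](C)CCOCc1ccccc1
F9 | step 18 | 15-(benzyloxy)labd-7-en-2β-ol | CC1=CC[C@H]2C(C)(C)C[C@@H](O)C[C@]2(C)[C@H]1CC[C@H](C)CCOCc1ccccc1
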